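(The readings come from a simulation for substances that don't exist, and the scatter is random.)

Slowness comes first: before I ask what a flask can reach, I ask whether its last change falls inside the asked time.

| flask | starting material | coupling partner | free catalyst | second catalyst | temperature | remark | time |
|---|---|---|---|---|---|---|---|
| south | 2 M | 1.2 equiv | 0.13 mol% | 0.11 mol% | 95 °C | run made earlier |  |
| north-east | 2 M | 1.2 equiv | 0.3 mol% | 0.11 mol% | 128 °C | run made earlier |  |
| alder | 2.0 M | 1.20 equiv | 0.2 mol% | 0.11 mol% | 80 °C |  | 6.0 h |
| elm | 2.0 M | 1.20 equiv | 0.2 mol% | 0.11 mol% | 100 °C |  | 6.0 h |
| cedar | 2.0 M | 1.20 equiv | 0.2 mol% | 0.11 mol% | 120 °C |  | 6.0 h |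
| oak | 2.0 M | 1.20 equiv | 0.2 mol% | 0.11 mol% | 140 °C |  | 6.0 h |

- south (time / min: product / %, starting material / %): 20.0: 55.4, 11.2; 40.0: 73.3, 0.8; 60.0: 78.4, 0; 80.0: 81.4, 0; 120: 81.5, 0
- north-east (time / min: product / %, starting material / %): 4.00: 44.1, 2.0; 8.00: 49.6, 0; 12.0: 48.2, 0.1; 15.0: 49.3, 0; 20.0: 50.1, 0.9

(readings scatter by 0.5 percentage points)

- what may be going on: starting material + free catalyst -> free catalyst + intermediate; coupling partner + second catalyst + intermediate -> second catalyst + product; coupling partner -> decomposed reagent

* the flask that comes out highest in amount of product, in percent of the starting material charged, or "all alike" when all lie within 1.5 percentage points (alder / elm / cedar / oak / all alike)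
* product at the end, in percent of the starting material charged, alder
* product at the end, in percent of the starting material charged, elm
* product at the end, in percent of the starting material charged, cedar
* product at the end, in percent of the starting material charged, oak

The ladder starts with the uptake of starting material. Read from the first reading of each run, starting material falls at about 0.109 min⁻¹ in the south run and about 0.978 min⁻¹ in the north-east run. Per unit of free catalyst, on a line of logarithm against inverse temperature, that gives alder a half-life of 8.28 min.

The next rung is the stall. In the readings, product stops moving near 80.0 min in the south run and near 8.00 min in the north-east run, so the south run takes ten times as long, though the two runs differ in free catalyst as well as in temperature. The same line puts alder's stall near 4.38 h, which is longer than the half-life and shorter than the 6.0 h allowed. So I expect alder to come close to its limit by the asked time, with starting material converted early and coupling finishing afterwards.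

The limit is a race for the coupling partner, which either couples, at a rate proportional to the intermediate, or decomposes, at a rate independent of it. With the starting material and the second catalyst held at one charge, and counting all starting material as intermediate from the beginning, this gives a selectivity factor I call the race number: the logarithm of the inverse of the fraction not turned into product, divided by the equivalents of partner not in product. The stalled runs give 4.38 for south and 0.994 for north-east, though their free catalyst differs. The logarithmic line gives alder a race number of 9.43, larger than oak's 0.615. Two Newton steps from south's yield give 94.6%, then 92.7% for alder.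

The forecast names alder, with 95%, 81%, 56% and 27% from alder to oak, its alder figure higher than my 92.7%, on the ground that “decomposition beats coupling more as temperature rises”.

The flasks give 95.1%, 79.9%, 55.5% and 30.4%, so alder stands highest.

    starting material + free catalyst → free catalyst + intermediate (k = 0.900 L mol⁻¹ s⁻¹, Ea = 51.0 kJ mol⁻¹)
    coupling partner + second catalyst + intermediate → second catalyst + product (k = 0.580 L² mol⁻² s⁻¹, Ea = 55.0 kJ mol⁻¹)
    coupling partner → decomposed reagent (k = 4.30 × 10⁻⁴ s⁻¹, Ea = 113 kJ mol⁻¹)
    (constants at 100 °C)

My race number gave alder 92.7% against the 95.1% found. Now take the neighbour, the same as alder but with 0.720 equiv of coupling partner, and keep the race number 9.43. One Newton step from a yield of 0.5 gives 62.1%. The neighbour gives 63.6% of product, and it ends with 36.4% as intermediate.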